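Taking one reagent spent per substrate lost, north-west cannot turn over substrate beyond 43.8% of its charge, while west has room up to 70.0%. How near each comes depends on how many reagent half-lives its time holds.

| setting | summer | dawn | north-west | west |
|---|---|---|---|---|
| substrate | 5 mM | 5 mM | 8.0 mM | 5.0 mM |
| reagent | 2.3 mM | 1.8 mM | 3.50 mM | 3.50 mM |
| free catalyst | 0.25 mM | 0.25 mM | 0.25 mM | 0.25 mM |
| remark | run made earlier | run made earlier |  |  |
| time |  |  | 10 min | 2.5 min |

| run | time / s | target / % | substrate / % |
|---|---|---|---|
| summer | 12.0 | 3.1 | 97.4 |
| summer | 25.0 | 5.4 | 94.0 |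
| summer | 40.0 | 6.8 | 90.6 |
| summer | 50.0 | 6.9 | 88.1 |
| summer | 60.0 | 7.3 | 87.2 |
| summer | 80.0 | 9.3 | 83.3 |
| summer | 90.0 | 10.2 | 82.2 |
| dawn | 12.0 | 1.2 | 98.1 |
| dawn | 25.0 | 3.3 | 95.4 |
| dawn | 40.0 | 5.5 | 93.5 |
| dawn | 50.0 | 6.0 | 90.9 |
| dawn | 60.0 | 6.4 | 89.7 |
| dawn | 80.0 | 8.1 | 87.6 |
| dawn | 90.0 | 8.6 | 85.7 |

(scatter of a reading: 0.5 percentage points)

* the winner by amount of target, in percent of the substrate charged; "neither" if no more than 2 percentage points parts them (north-west / west / neither)
* how much target is there at the end, in percent of the substrate charged: north-west
* how much target is there at the end, in percent of the substrate charged: west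

- a reading or a percentage of target counts all its forms, free or not

Summer and dawn look nearly the same, with reagent the one difference. At 90.0 s, summer has lost 17.8% of its substrate and dawn 14.3%. That reading gives a ratio of 1.24 beside a reagent ratio of 1.28, so the pace follows reagent.

Writing the rate as k × substrate × reagent, with first order in substrate assumed, summer's last reading and its mean reagent give k = 0.00117 mM⁻¹ s⁻¹. Reagent then has a pseudo-first-order half-life τ = ln 2/(k × substrate charged). The count n = time/τ comes to 8.13 for north-west and 1.27 for west. This half-life count runs high, since τ is taken at full substrate and substrate falls.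

This reckoning therefore puts north-west near its ceiling and west at about 41.0% turned over.

The forecast names west, with north-west at 1% (0.2% to 9%) and west at 13.5% (11.5% to 16%), on the ground that “reagent is nearly exhausted, so target has mostly decayed”.

The flask gives north-west: north-west 32.4%, west 22.1%.

    reagent + free catalyst ⇌ catalyst intermediate A (K = 42.0 M⁻¹, k = 57.0 M⁻¹ s⁻¹)
    crystals ⇌ target, rate k2*(cs2 - [target]) while solid is left; crystals form when [target] > cs2 (solubility = 0.550 mM, k = 1.10 s⁻¹)
    substrate + catalyst intermediate A → catalyst intermediate B (k = 230 M⁻¹ s⁻¹)
    catalyst intermediate B → free catalyst + target (k = 0.630 s⁻¹)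
    target ⇌ isomer of the product (K = 1.50, k = 0.0230 s⁻¹)

The count runs high, as expected. North-west keeps 2.2% of its reagent, which is 5.51 half-lives against 8.13 counted, and its conversion of 42.8% stands just under the ceiling of 43.8%. West read at 10 min counts 5.08 and keeps 8.8% of its reagent, or 3.51 half-lives. North-west's target stays in part because target saturates: of its 32.4% of target, crystals make 25.6% of the substrate charged, and without saturation north-west ends at 17.2%. West trails north-west in part because its time is short and catalyst intermediate A goes back to reagent + free catalyst: west reaches 41.5% without that undoing and 53.1% after 25.0 min.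

The earlier runs and the new flask were generated by integration for substances that don't exist; the scatter is artificial.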